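The route rests on cutting C6–C7 and C8–C9, the two oxepane bonds that flank the C7–C8 unit. C7 also holds O22 of the bridging lactone C20(=O)–O22, so that lactone can be redrawn as an isopropenyl ester hanging from C11 of a 3(2H)-furanone. One irradiation adds the ester alkene C7=C8 across the enone C9=C6. It closes the dioxanone, the seven-membered lactone and a sacrificial cyclobutane, and it sets C7 from C11. Heterolysis of the push–pull bond C6–C9 then releases the 6,8-dioxabicyclo[3.2.2]nonane core. The precursor is isopropenyl (R)-2-(3-chloropropyl)-5-(2-silyloxyethyl)-3-oxo-2,3-dihydrofuran-2-carboxylate.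

Key step: step 11

Atom labels:
- C1–C5 are the chain on C6 (C1 = CH2OH, C2=C3, methyl on C3).
- C6 is the ring O–CH, C7 is C(CH3)–O, C8 and C9 are ring CH2, C10 is CHOH and C11 is the quaternary carbon.
- C12–C16 are the chain on C11 (C14=C15, methyl on C15, C16 = CH2OH).
- C20 is the lactone C=O, O21 the ether oxygen and O22 the lactone oxygen.
- The target is (6S,7R,10S,11R) with both alkenes Z.
- In the systematic names position 1 = C11, 2 = C10, 5 = C7 and 9 = C6.
- TBDPS = tert-butyldiphenylsilyl, TBS = tert-butyldimethylsilyl, TES = triethylsilyl.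

Assumption: the sense of induction in step 8 is taken over from carbocyclic five-membered β-keto esters. If the adduct proves to be (S), the quinidine-derived pseudoenantiomer, 9-O-(phenanthren-9-yl)cupreidine, is used under the same conditions.

Design remarks:
- **Enol ester timing.** The enol ester is made from an aromatic 3-silyloxyfuroic acid, before C11 becomes quaternary. A 2,2-disubstituted 3-oxo acid would lose CO2 to give a hydroxyfuran.
- **Chlorine on C14.** C14 carries chlorine, not a protected hydroxyl, because a free C14 hydroxyl can lactonise onto C20 or add to C10. The chloride ignores light, Lewis acid, fluoride, borohydride and zinc, and it becomes the phosphonium salt directly.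
- **Stereocentres from the photocycloaddition.** It creates three stereocentres (C6, C7, C9). C9 is erased and C6 is re-set in step 12, so only C7 reaches the target.
- **Ionic opening of C6–C9.** In the cage this bond lies near the plane of the C10 carbonyl, while C8–C9 stands almost parallel to its π orbital. A ketyl could therefore break the wrong bond. Only C6–C9 has a donor at one end and an acceptor at the other.
- **Hydride delivery to C10.** The hydrogen on C10 has to enter from the groove between the ether bridge and the carbon bridge, which also holds the C6 arm. An external hydride should prefer the open lactone side, so the C4 hydroxyl is used to carry the hydride.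
- **No lactone-reducing reagent after step 11.** Both allylic alcohols arrive at the alcohol oxidation level.

Step 1
Reactants: 1 but-3-yn-1-ol
Product: 2 tert-butyl(but-3-yn-1-yloxy)diphenylsilane
Conditions: TBDPSCl, imidazole, CH2Cl2, 0 °C to rt
Reagents that add atoms: tert-butyl(chloro)diphenylsilane, CC(C)(C)[Si](Cl)(c1ccccc1)c1ccccc1
Why: Routine silylation of a primary alcohol; the robust TBDPS group is the only silyl ether that has to last until step 12.

Step 2
Reactants: 2 tert-butyl(but-3-yn-1-yloxy)diphenylsilane; 3 benzyl chloroformate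
Product: 5 benzyl 5-[(tert-butyldiphenylsilyl)oxy]pent-2-ynoate, via lithium acetylide 4 (not isolated)
Conditions: n-BuLi, THF, −78 °C; then 3, −78 to 0 °C
Reagents that add atoms: none
Why: C-acylation of a lithium acetylide by a chloroformate is the standard way to 2-ynoates, and the benzyl ester ensures that the alkoxide released in step 3 cannot scramble the esters.

Step 3
Reactants: 5 benzyl 5-[(tert-butyldiphenylsilyl)oxy]pent-2-ynoate; 6 benzyl glycolate
Product: 8 benzyl 5-{2-[(tert-butyldiphenylsilyl)oxy]ethyl}-3-hydroxyfuran-2-carboxylate, via enol ether diester 7 (not isolated)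
Conditions: NaH, THF, 0 °C to rt; then 1 M HCl
Reagents that add atoms: none
Why: Oxa-Michael addition of the glycolate alkoxide to the ynoate followed by Dieckmann condensation (the oxygen counterpart of the Fiesselmann thiophene synthesis) ends in an aromatic furanolate, which also shields the silyloxyethyl arm from E1cB loss of silanolate.

Step 4
Reactants: 8 benzyl 5-{2-[(tert-butyldiphenylsilyl)oxy]ethyl}-3-hydroxyfuran-2-carboxylate
Product: 9 benzyl 3-[(tert-butyldimethylsilyl)oxy]-5-{2-[(tert-butyldiphenylsilyl)oxy]ethyl}furan-2-carboxylate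
Conditions: TBSCl, imidazole, DMF, rt
Reagents that add atoms: tert-butyl(chloro)dimethylsilane, CC(C)(C)[Si](C)(C)Cl
Why: O-silylation of the acidic enol locks the β-keto ester as a plain furan, so the acid freed in step 5 is an ordinary furoic acid and not a β-keto acid.

Step 5
Reactants: 9 benzyl 3-[(tert-butyldimethylsilyl)oxy]-5-{2-[(tert-butyldiphenylsilyl)oxy]ethyl}furan-2-carboxylate
Product: 10 3-[(tert-butyldimethylsilyl)oxy]-5-{2-[(tert-butyldiphenylsilyl)oxy]ethyl}furan-2-carboxylic acid
Conditions: H2 (1 atm), 10% Pd/C, EtOAc, rt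
Reagents that add atoms: none
Why: Hydrogenolysis of a benzyl ester is neutral and leaves both silyl ethers and the acceptor-substituted furan untouched.

Step 6
Reactants: 10 3-[(tert-butyldimethylsilyl)oxy]-5-{2-[(tert-butyldiphenylsilyl)oxy]ethyl}furan-2-carboxylic acid; 11 propyne
Product: 12 prop-1-en-2-yl 3-[(tert-butyldimethylsilyl)oxy]-5-{2-[(tert-butyldiphenylsilyl)oxy]ethyl}furan-2-carboxylate
Conditions: [RuCl2(p-cymene)]2 (1 mol%), P(2-furyl)3, Na2CO3 (cat.), toluene, 50 °C, sealed vessel
Reagents that add atoms: none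
Why: Ruthenium-catalysed Markovnikov addition of a carboxylic acid to a terminal alkyne gives the geminal (isopropenyl) enol ester under nearly neutral conditions and brings in C7, C8 and the C7 methyl group.

Step 7
Reactants: 12 prop-1-en-2-yl 3-[(tert-butyldimethylsilyl)oxy]-5-{2-[(tert-butyldiphenylsilyl)oxy]ethyl}furan-2-carboxylate
Product: 13 prop-1-en-2-yl 5-{2-[(tert-butyldiphenylsilyl)oxy]ethyl}-3-hydroxyfuran-2-carboxylate
Conditions: Bu4NF, AcOH (1:1, 1.05 equiv), THF, 0 °C
Reagents that add atoms: none
Why: An enol (aryl-type) silyl ether is cleaved by buffered fluoride far faster than a primary alkyl TBDPS ether, and the acetic acid buffer prevents acyl transfer from the enol ester.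

Step 8
Reactants: 13 prop-1-en-2-yl 5-{2-[(tert-butyldiphenylsilyl)oxy]ethyl}-3-hydroxyfuran-2-carboxylate; 14 acrolein
Product: 15 prop-1-en-2-yl (2R)-5-{2-[(tert-butyldiphenylsilyl)oxy]ethyl}-3-oxo-2-(3-oxopropyl)-2,3-dihydrofuran-2-carboxylate
Conditions: 9-O-(phenanthren-9-yl)cupreine (10 mol%), CH2Cl2, −25 °C
Reagents that add atoms: none
Why: Bifunctional cinchona-catalysed Michael addition of a cyclic β-keto ester to acrolein, in which the quinuclidine takes the enol proton, the 6'-hydroxyl binds acrolein, and attack through C2 of the furanolate on one enantiotopic face creates the quaternary centre C11 as (R).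

Step 9
Reactants: 15 prop-1-en-2-yl (2R)-5-{2-[(tert-butyldiphenylsilyl)oxy]ethyl}-3-oxo-2-(3-oxopropyl)-2,3-dihydrofuran-2-carboxylate
Product: 16 prop-1-en-2-yl (2R)-5-{2-[(tert-butyldiphenylsilyl)oxy]ethyl}-2-(3-hydroxypropyl)-3-oxo-2,3-dihydrofuran-2-carboxylate
Conditions: Me4NBH(OAc)3, MeCN/AcOH, −10 °C to rt; work-up at pH 5–6, used at once
Reagents that add atoms: none
Why: Triacetoxyborohydride reduces the aldehyde but neither the vinylogous-ester ketone nor the esters, and the acidic medium never forms an alkoxide, which holds back δ-lactonisation onto the enol ester.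

Step 10
Reactants: 16 prop-1-en-2-yl (2R)-5-{2-[(tert-butyldiphenylsilyl)oxy]ethyl}-2-(3-hydroxypropyl)-3-oxo-2,3-dihydrofuran-2-carboxylate
Product: 17 prop-1-en-2-yl (2R)-2-(3-chloropropyl)-5-{2-[(tert-butyldiphenylsilyl)oxy]ethyl}-3-oxo-2,3-dihydrofuran-2-carboxylate
Conditions: PPh3, N-chlorosuccinimide, CH2Cl2, 0 °C
Reagents that add atoms: N-chlorosuccinimide, O=C1CCC(=O)N1Cl
Why: Appel-type chlorination under neutral conditions removes the nucleophilic hydroxyl and leaves a spectator group that later becomes the phosphonium salt.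

Step 11
Reactants: 17 prop-1-en-2-yl (2R)-2-(3-chloropropyl)-5-{2-[(tert-butyldiphenylsilyl)oxy]ethyl}-3-oxo-2,3-dihydrofuran-2-carboxylate
Product: 18 caged photoadduct (6S,7R,9S,11R): tricyclic keto lactone containing the cyclobutane C6–C7–C8–C9
Conditions: hν (350 nm lamps, Pyrex), degassed MeCN (3 mM), 10 °C
Reagents that add atoms: none
Why: Excitation of the vinylogous-ester chromophore and intersystem crossing give the twisted enone triplet, which bonds C6 to C7 and, after spin inversion of the 1,4-biradical, C9 to C8 (bonding in the reverse order leads to the same adduct). The closest known reactions are the intramolecular enone–alkene [2+2] photocycloaddition of 2-alkenyl-3(2H)-furanones and the head-to-tail addition of isopropenyl esters to cyclic enones that opens a de Mayo sequence. The C6–C7 bond closes the 1,4-dioxan-2-one (O21, C11, C20, O22, C7, C6) in a 6-exo-trig mode, and the C8–C9 radical recombination closes the cyclobutane (C6, C7, C8, C9) and with it the seven-membered lactone ring (C7, C8, C9, C10, C11, C20, O22). C11 controls all three new centres: the two-atom tether lets the alkene reach only the furanone face that carries C20, so C6 and C9 become cis-fused on that face, and at C7 the tether oxygen O22 must point back to C11, which turns the methyl group outward and gives (7R). The step needs head-to-tail regiochemistry (C7 to the β-carbon C6 and not to C9), for which the tether allows both orientations, and it relies on the polarity match between the electron-rich terminus C8 of the enol ester and the α-carbon C9 of the excited enone. High dilution suppresses dimerisation, the 350 nm window leaves the enol ester, the silyl arenes and the C–Cl bond unexcited, and the fully substituted C11 cannot epimerise.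

Step 12
Reactants: 18 caged photoadduct
Product: 20 (1R,5R,9S)-1-(3-chloropropyl)-9-(2-hydroxyethyl)-5-methyl-6,8-dioxabicyclo[3.2.2]nonane-2,7-dione, via triethylsilyl enol ether 19 (not isolated)
Conditions: Et3SiH (5 equiv), Et3SiOTf (0.3 equiv), CH2Cl2, −78 to −20 °C; then HF·pyridine, THF, 0 °C to rt
Reagents that add atoms: none
Why: Proposed new method: Et3SiOTf silylates the C10 carbonyl oxygen while a lone pair of O21, antiperiplanar to C6–C9, pushes this strained bond open (the only ring bond with a donor at one end and an acceptor at the other) to give the oxocarbenium ion O21=C6 and the silyl enol ether C9=C10; Et3SiH then transfers hydride to C6 from the side of the flat lactone bridge, opposite to the departing C9 and away from the C8 methylene, which sets (6S) and regenerates Et3SiOTf, and HF·pyridine finally cleaves the enol ether and the TBDPS ether; the closest known reaction types are the retro-aldol step of the de Mayo sequence, the Lewis-acid opening of alkoxy-substituted donor–acceptor cyclobutanes by nucleophiles and the silane reduction of cyclic oxocarbenium ions.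

Step 13
Reactants: 20 (1R,5R,9S)-1-(3-chloropropyl)-9-(2-hydroxyethyl)-5-methyl-6,8-dioxabicyclo[3.2.2]nonane-2,7-dione
Product: 21 (1R,2S,5R,9S)-1-(3-chloropropyl)-2-hydroxy-9-(2-hydroxyethyl)-5-methyl-6,8-dioxabicyclo[3.2.2]nonan-7-one
Conditions: Me4NBH(OAc)3, MeCN/AcOH, −20 °C to rt; aqueous potassium sodium tartrate
Reagents that add atoms: none
Why: Saksena–Evans reduction, in which the C4 hydroxyl, whose arm lies in the groove between the ether bridge (C6–O21) and the carbon bridge (C8–C10), replaces an acetate on boron and hands the hydride to the face of C10 turned to that groove, so that the new hydroxyl points to the lactone bridge (10S) while the free reagent is too weak to reduce the ketone from outside.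

Step 14
Reactants: 21 (1R,2S,5R,9S)-1-(3-chloropropyl)-2-hydroxy-9-(2-hydroxyethyl)-5-methyl-6,8-dioxabicyclo[3.2.2]nonan-7-one
Product: 22 (1R,2S,5R,9S)-1-(3-chloropropyl)-2-hydroxy-9-(2-iodoethyl)-5-methyl-6,8-dioxabicyclo[3.2.2]nonan-7-one
Conditions: I2, PPh3, imidazole, CH2Cl2, 0 °C
Reagents that add atoms: iodine, II
Why: The Appel iodination takes the primary hydroxyl only, since the C10 hydroxyl next to the quaternary C11 is too hindered to be activated and lies on the face opposite to the arm, so no cyclic ether can form.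

Step 15
Reactants: 22 (1R,2S,5R,9S)-1-(3-chloropropyl)-2-hydroxy-9-(2-iodoethyl)-5-methyl-6,8-dioxabicyclo[3.2.2]nonan-7-one
Product: 23 (1R,2S,5R,9S)-1-(3-chloropropyl)-9-(2-iodoethyl)-5-methyl-2-[(triethylsilyl)oxy]-6,8-dioxabicyclo[3.2.2]nonan-7-one
Conditions: Et3SiOTf, 2,6-lutidine, CH2Cl2, −40 to 0 °C
Reagents that add atoms: triethylsilyl trifluoromethanesulfonate, CC[Si](CC)(CC)OS(=O)(=O)C(F)(F)F
Why: A silyl triflate silylates even this hindered secondary alcohol and so removes the only acidic proton before the organozinc and ylide steps.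

Step 16
Reactants: 24 but-2-yn-1-ol
Product: 26 (Z)-3-iodobut-2-en-1-ol, via cyclic alkenylaluminate 25 (not isolated)
Conditions: NaAlH2(OCH2CH2OMe)2, Et2O, 0 °C to rt; then I2, THF, −78 °C
Reagents that add atoms: iodine, II
Why: Hydroxyl-directed trans-hydroalumination places aluminium on C3 cis to the CH2O group in a five-membered aluminate, and iodinolysis with retention gives the Z-iodide.

Step 17
Reactants: 26 (Z)-3-iodobut-2-en-1-ol
Product: 27 tert-butyl{[(2Z)-3-iodobut-2-en-1-yl]oxy}dimethylsilane
Conditions: TBSCl, imidazole, CH2Cl2, 0 °C to rt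
Reagents that add atoms: tert-butyl(chloro)dimethylsilane, CC(C)(C)[Si](C)(C)Cl
Why: Routine silylation that hides the allylic hydroxyl from the organozinc reagent and is removed with the other silyl groups at the end.

Step 18
Reactants: 23 (1R,2S,5R,9S)-1-(3-chloropropyl)-9-(2-iodoethyl)-5-methyl-2-[(triethylsilyl)oxy]-6,8-dioxabicyclo[3.2.2]nonan-7-one; 27 tert-butyl{[(2Z)-3-iodobut-2-en-1-yl]oxy}dimethylsilane
Product: 29 (1R,2S,5R,9S)-9-{(3Z)-5-[(tert-butyldimethylsilyl)oxy]-3-methylpent-3-en-1-yl}-1-(3-chloropropyl)-5-methyl-2-[(triethylsilyl)oxy]-6,8-dioxabicyclo[3.2.2]nonan-7-one, via alkylzinc iodide 28 (not isolated)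
Conditions: activated Zn dust, LiCl, THF, 30 °C; then 27, PdCl2(dppf) (5 mol%), THF, rt to 45 °C
Reagents that add atoms: none
Why: Negishi sp3–sp2 coupling, in which zinc inserts only into the primary C–I bond (C–Cl, lactone and silyl ethers are tolerated) and the palladium-catalysed coupling with the alkenyl iodide goes with retention, which fixes the Z geometry of C2=C3.

Step 19
Reactants: 29 the coupled chloride
Product: 31 {3-[(1R,2S,5R,9S)-9-{(3Z)-5-[(tert-butyldimethylsilyl)oxy]-3-methylpent-3-en-1-yl}-5-methyl-7-oxo-2-[(triethylsilyl)oxy]-6,8-dioxabicyclo[3.2.2]nonan-1-yl]propyl}triphenylphosphonium iodide, via primary iodide 30 (not isolated)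
Conditions: NaI, PPh3, NaHCO3, MeCN, reflux
Reagents that add atoms: triphenylphosphine, c1ccc(cc1)P(c1ccccc1)c1ccccc1; sodium iodide, [Na+].[I-]
Why: Finkelstein exchange feeds the SN2 reaction with PPh3, so the unhindered primary chloride becomes the phosphonium iodide in one flask while NaHCO3 intercepts traces of acid.

Step 20
Reactants: 31 the phosphonium iodide; 32 1-[(tert-butyldimethylsilyl)oxy]propan-2-one
Product: 34 (1R,2S,5R,9S)-1-{(3Z)-5-[(tert-butyldimethylsilyl)oxy]-4-methylpent-3-en-1-yl}-9-{(3Z)-5-[(tert-butyldimethylsilyl)oxy]-3-methylpent-3-en-1-yl}-5-methyl-2-[(triethylsilyl)oxy]-6,8-dioxabicyclo[3.2.2]nonan-7-one, via phosphonium ylide 33 (not isolated)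
Conditions: KN(SiMe3)2, THF, −78 °C; then 32, −78 °C to rt
Reagents that add atoms: none
Why: Wittig reaction of a non-stabilised ylide (potassium base, lithium-free) with an α-silyloxy ketone, a pairing known to favour the Z-trisubstituted allylic ether (chain cis to CH2O) through the kinetic cis-oxaphosphetane, and at −78 °C the olefination should outrun attack of the ylide on the hindered lactone.

Step 21
Reactants: 34 the tris-silyl ether
Product: 35 target, (1R,2S,5R,9S)-2-hydroxy-9-[(3Z)-5-hydroxy-3-methylpent-3-en-1-yl]-1-[(3Z)-5-hydroxy-4-methylpent-3-en-1-yl]-5-methyl-6,8-dioxabicyclo[3.2.2]nonan-7-one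
Conditions: HF·pyridine, pyridine, THF, 0 °C to rt
Reagents that add atoms: none
Why: Fluoride cleavage of the three silyl ethers under weakly acidic, non-nucleophilic conditions leaves the lactone, both alkene geometries and all four stereocentres untouched.

Compound list
1 | but-3-yn-1-ol | C#CCCO | starting material
2 | tert-butyl(but-3-yn-1-yloxy)diphenylsilane | C#CCCO[Si](c1ccccc1)(c1ccccc1)C(C)(C)C | intermediate
3 | benzyl chloroformate | O=C(Cl)OCc1ccccc1 | starting material
4 | lithium acetylide of 2 (not isolated) | [Li]C#CCCO[Si](c1ccccc1)(c1ccccc1)C(C)(C)C | intermediate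
5 | benzyl 5-[(tert-butyldiphenylsilyl)oxy]pent-2-ynoate | O=C(OCc1ccccc1)C#CCCO[Si](c1ccccc1)(c1ccccc1)C(C)(C)C | intermediate
6 | benzyl glycolate | OCC(=O)OCc1ccccc1 | starting material
7 | benzyl (2Z)-3-[2-(benzyloxy)-2-oxoethoxy]-5-[(tert-butyldiphenylsilyl)oxy]pent-2-enoate (not isolated) | O=C(OCc1ccccc1)CO/C(CCO[Si](c1ccccc1)(c1ccccc1)C(C)(C)C)=C\C(=O)OCc1ccccc1 | intermediate
8 | benzyl 5-{2-[(tert-butyldiphenylsilyl)oxy]ethyl}-3-hydroxyfuran-2-carboxylate | O=C(OCc1ccccc1)c1oc(CCO[Si](c2ccccc2)(c2ccccc2)C(C)(C)C)cc1O | intermediate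
9 | benzyl 3-[(tert-butyldimethylsilyl)oxy]-5-{2-[(tert-butyldiphenylsilyl)oxy]ethyl}furan-2-carboxylate | O=C(OCc1ccccc1)c1oc(CCO[Si](c2ccccc2)(c2ccccc2)C(C)(C)C)cc1O[Si](C)(C)C(C)(C)C | intermediate
10 | 3-[(tert-butyldimethylsilyl)oxy]-5-{2-[(tert-butyldiphenylsilyl)oxy]ethyl}furan-2-carboxylic acid | O=C(O)c1oc(CCO[Si](c2ccccc2)(c2ccccc2)C(C)(C)C)cc1O[Si](C)(C)C(C)(C)C | intermediate
11 | propyne | CC#C | starting material
12 | prop-1-en-2-yl 3-[(tert-butyldimethylsilyl)oxy]-5-{2-[(tert-butyldiphenylsilyl)oxy]ethyl}furan-2-carboxylate | C=C(C)OC(=O)c1oc(CCO[Si](c2ccccc2)(c2ccccc2)C(C)(C)C)cc1O[Si](C)(C)C(C)(C)C | intermediate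
13 | prop-1-en-2-yl 5-{2-[(tert-butyldiphenylsilyl)oxy]ethyl}-3-hydroxyfuran-2-carboxylate | C=C(C)OC(=O)c1oc(CCO[Si](c2ccccc2)(c2ccccc2)C(C)(C)C)cc1O | intermediate
14 | acrolein | C=CC=O | starting material
15 | prop-1-en-2-yl (2R)-5-{2-[(tert-butyldiphenylsilyl)oxy]ethyl}-3-oxo-2-(3-oxopropyl)-2,3-dihydrofuran-2-carboxylate | O=CCC[C@@]1(C(=O)OC(C)=C)OC(CCO[Si](c2ccccc2)(c2ccccc2)C(C)(C)C)=CC1=O | intermediate
16 | prop-1-en-2-yl (2R)-5-{2-[(tert-butyldiphenylsilyl)oxy]ethyl}-2-(3-hydroxypropyl)-3-oxo-2,3-dihydrofuran-2-carboxylate | OCCC[C@@]1(C(=O)OC(C)=C)OC(CCO[Si](c2ccccc2)(c2ccccc2)C(C)(C)C)=CC1=O | intermediate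
17 | prop-1-en-2-yl (2R)-2-(3-chloropropyl)-5-{2-[(tert-butyldiphenylsilyl)oxy]ethyl}-3-oxo-2,3-dihydrofuran-2-carboxylate (photoprecursor) | ClCCC[C@@]1(C(=O)OC(C)=C)OC(CCO[Si](c2ccccc2)(c2ccccc2)C(C)(C)C)=CC1=O | intermediate
18 | caged photoadduct (6S,7R,9S,11R), bicyclic core with an extra C6–C9 bond | ClCCC[C@@]12O[C@]3(CCO[Si](c4ccccc4)(c4ccccc4)C(C)(C)C)[C@@](C)(C[C@@H]3C1=O)OC2=O | intermediate
19 | ring-opened triethylsilyl enol ether C9=C10 (6S,7R,11R) (not isolated) | ClCCC[C@@]12O[C@@H](CCO[Si](c3ccccc3)(c3ccccc3)C(C)(C)C)[C@@](C)(CC=C1O[Si](CC)(CC)CC)OC2=O | intermediate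
20 | (1R,5R,9S)-1-(3-chloropropyl)-9-(2-hydroxyethyl)-5-methyl-6,8-dioxabicyclo[3.2.2]nonane-2,7-dione | ClCCC[C@@]12O[C@@H](CCO)[C@@](C)(CCC1=O)OC2=O | intermediate
21 | (1R,2S,5R,9S)-1-(3-chloropropyl)-2-hydroxy-9-(2-hydroxyethyl)-5-methyl-6,8-dioxabicyclo[3.2.2]nonan-7-one | ClCCC[C@@]12O[C@@H](CCO)[C@@](C)(CC[C@@H]1O)OC2=O | intermediate
22 | (1R,2S,5R,9S)-1-(3-chloropropyl)-2-hydroxy-9-(2-iodoethyl)-5-methyl-6,8-dioxabicyclo[3.2.2]nonan-7-one | ClCCC[C@@]12O[C@@H](CCI)[C@@](C)(CC[C@@H]1O)OC2=O | intermediate
23 | (1R,2S,5R,9S)-1-(3-chloropropyl)-9-(2-iodoethyl)-5-methyl-2-[(triethylsilyl)oxy]-6,8-dioxabicyclo[3.2.2]nonan-7-one | ClCCC[C@@]12O[C@@H](CCI)[C@@](C)(CC[C@@H]1O[Si](CC)(CC)CC)OC2=O | intermediate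
24 | but-2-yn-1-ol | CC#CCO | starting material
25 | sodium cyclic alkenylaluminate (not isolated) | CC1=CCO[Al-]1(OCCOC)OCCOC.[Na+] | intermediate
26 | (Z)-3-iodobut-2-en-1-ol | C/C(I)=C/CO | intermediate
27 | tert-butyl{[(2Z)-3-iodobut-2-en-1-yl]oxy}dimethylsilane | C/C(I)=C/CO[Si](C)(C)C(C)(C)C | intermediate
28 | alkylzinc iodide from 23 (not isolated) | ClCCC[C@@]12O[C@@H](CC[Zn]I)[C@@](C)(CC[C@@H]1O[Si](CC)(CC)CC)OC2=O | intermediate
29 | coupled chloride with the complete Z chain on C6 | ClCCC[C@@]12O[C@@H](CC/C(C)=C\CO[Si](C)(C)C(C)(C)C)[C@@](C)(CC[C@@H]1O[Si](CC)(CC)CC)OC2=O | intermediate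
30 | primary iodide from 29 (not isolated) | ICCC[C@@]12O[C@@H](CC/C(C)=C\CO[Si](C)(C)C(C)(C)C)[C@@](C)(CC[C@@H]1O[Si](CC)(CC)CC)OC2=O | intermediate
31 | C14 triphenylphosphonium iodide | [I-].c3ccccc3[P+](c3ccccc3)(c3ccccc3)CCC[C@@]12O[C@@H](CC/C(C)=C\CO[Si](C)(C)C(C)(C)C)[C@@](C)(CC[C@@H]1O[Si](CC)(CC)CC)OC2=O | intermediate
32 | 1-[(tert-butyldimethylsilyl)oxy]propan-2-one | CC(=O)CO[Si](C)(C)C(C)(C)C | starting material
33 | phosphonium ylide from 31 (not isolated) | c3ccccc3P(c3ccccc3)(c3ccccc3)=CCC[C@@]12O[C@@H](CC/C(C)=C\CO[Si](C)(C)C(C)(C)C)[C@@](C)(CC[C@@H]1O[Si](CC)(CC)CC)OC2=O | intermediate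
34 | tris-silyl ether of the target | C/C(=C/CC[C@@]12O[C@@H](CC/C(C)=C\CO[Si](C)(C)C(C)(C)C)[C@@](C)(CC[C@@H]1O[Si](CC)(CC)CC)OC2=O)CO[Si](C)(C)C(C)(C)C | intermediate
35 | CNP0105745.1, (1R,2S,5R,9S)-2-hydroxy-9-[(3Z)-5-hydroxy-3-methylpent-3-en-1-yl]-1-[(3Z)-5-hydroxy-4-methylpent-3-en-1-yl]-5-methyl-6,8-dioxabicyclo[3.2.2]nonan-7-one | C/C(=C/CC[C@@]12O[C@@H](CC/C(C)=C\CO)[C@@](C)(CC[C@@H]1O)OC2=O)CO | target

Total step count: 21. Longest linear sequence: 19 steps (steps 1–15 and 18–21); steps 16 and 17 form the side branch.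

Steps most likely to fail

1. **Step 12.** The bond to be broken lies close to the plane of the C10 carbonyl group, so ionisation may be slow. The ion pair may collapse back to the cage or lose a proton from C5 before the silane arrives, and hydride transfer may lose its facial bias. The fallback uses known radical chemistry and sets out from 18. Bu3SnH and AIBN in refluxing benzene generate the O-stannyl ketyl at C10. Opening of the cyclobutane toward the tertiary, oxygen-stabilised C6 radical, followed by hydrogen transfer from the stannane on the lactone side, would give the tributyltin enolate F5. This is hydrolysed on work-up to the TBDPS-protected keto lactone F6. HF·pyridine then frees the C4 hydroxyl, and the route is rejoined at 20.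

2. **Step 11.** The ester tether rests mainly in its extended conformer, from which the alkene cannot reach the ring. Unproductive decay of the triplet, hydrogen abstraction from the arms, or bonding of C7 to C9 (head to head) may then take over. The fallback makes the same two bonds without the tether and sets out from 8.
   - The Michael addition of step 8 would give the benzyl ester aldehyde F1.
   - Me4NBH(OAc)3 would give the alcohol F2, and PPh3 with N-chlorosuccinimide the chloride F3.
   - Irradiation at 350 nm in isopropenyl acetate is a head-to-tail intermolecular enone–enol ester photocycloaddition. Among its diastereomers it would give the acetoxycyclobutane F4, in which the acetoxy group and the benzyl ester lie on the same face.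
   - K2CO3 in methanol removes the acetyl group. Only this isomer can close the lactone with loss of benzyl alcohol, which rejoins the route at 18.

3. **Step 13.** Exchange of the remote hydroxyl onto boron, or the medium-ring transition state, may be too slow. Undirected attack from the open lactone side would then erode the selectivity at C10. The fallback replaces substrate direction by reagent control and sets out from 20. It is a Corey–Bakshi–Shibata reduction with (R)-2-methyl-CBS-oxazaborolidine and BH3·SMe2 in THF at −20 °C, in which the C4 hydroxyl is taken up as a borate and freed on work-up. The catalyst binds the carbonyl lone pair on the side of the C9 methylene and tells it apart from the quaternary C11. This calls for the (S)-alcohol and leads directly to 19's successor in the route, compound 21, without any new compound.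

Further compounds
F1 | step 11 | benzyl (2R)-5-{2-[(tert-butyldiphenylsilyl)oxy]ethyl}-3-oxo-2-(3-oxopropyl)-2,3-dihydrofuran-2-carboxylate | O=CCC[C@@]1(C(=O)OCc2ccccc2)OC(CCO[Si](c2ccccc2)(c2ccccc2)C(C)(C)C)=CC1=O
F2 | step 11 | benzyl (2R)-5-{2-[(tert-butyldiphenylsilyl)oxy]ethyl}-2-(3-hydroxypropyl)-3-oxo-2,3-dihydrofuran-2-carboxylate | OCCC[C@@]1(C(=O)OCc2ccccc2)OC(CCO[Si](c2ccccc2)(c2ccccc2)C(C)(C)C)=CC1=O
F3 | step 11 | benzyl (2R)-2-(3-chloropropyl)-5-{2-[(tert-butyldiphenylsilyl)oxy]ethyl}-3-oxo-2,3-dihydrofuran-2-carboxylate | ClCCC[C@@]1(C(=O)OCc2ccccc2)OC(CCO[Si](c2ccccc2)(c2ccccc2)C(C)(C)C)=CC1=O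
F4 | step 11 | head-to-tail acetoxycyclobutane adduct (6S,7R,9S,11R) with acetoxy and benzyl ester on the same face | ClCCC[C@@]1(C(=O)OCc2ccccc2)O[C@]2(CCO[Si](c3ccccc3)(c3ccccc3)C(C)(C)C)[C@](C)(OC(C)=O)C[C@@H]2C1=O
F5 | step 12 | ring-opened tributyltin enolate (6S,7R,11R) | ClCCC[C@@]12O[C@@H](CCO[Si](c3ccccc3)(c3ccccc3)C(C)(C)C)[C@@](C)(CC=C1O[Sn](CCCC)(CCCC)CCCC)OC2=O
F6 | step 12 | (1R,5R,9S)-9-{2-[(tert-butyldiphenylsilyl)oxy]ethyl}-1-(3-chloropropyl)-5-methyl-6,8-dioxabicyclo[3.2.2]nonane-2,7-dione | ClCCC[C@@]12O[C@@H](CCO[Si](c3ccccc3)(c3ccccc3)C(C)(C)C)[C@@](C)(CCC1=O)OC2=O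
F0 | step 13 | none | none
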